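**Plan**

- Retrosynthesis: cut the C4–O ester, then the C3–isopropyl bond, then the two seven‑ring bonds C3a–C4 and C6–C7 together, then C8a–CH3 (azulene numbering throughout).
- Enabling feature: in the cycloheptene ring the allylic carbinol unit C4(O)–C5=C6(CH3) lies between C3a, which is α to the five‑ring carbonyl carbon C3, and C7, the end of the two‑carbon arm on quaternary C8a. It is therefore excised as (Z)‑3‑iodobut‑2‑enal, an aldehyde and an alkenyl iodide in one piece.
- Forward: five‑membered ring first (cyclopentenone with a 2‑iodoethyl arm), then C8a by asymmetric conjugate methylation with trapping of the regiodefined enolate, then the seven‑membered ring by a one‑flask (4+3) annulation, then isopropyl addition and esterification.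
- Stereochemistry: C8a from the chiral ligand on Cu(OTf)2; C3a and C4 from an anti‑selective chair aldol on the enolate face syn to the C8a methyl group (this gives the trans ring fusion, since closure at C6–C7 touches no stereocentre); C3 from addition anti to the C3a substituent and the angular methyl group.

Key step: step 6

Remark: the aldehyde in step 6 is assumed to approach the enolate syn to the methyl group and anti to the larger 2‑iodoethyl arm; this is the main uncertainty of the route and is treated under the risks.

**Route**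

Step 1
Reactants: 1 3-ethoxycyclopent-2-en-1-one
Product: 3 3-ethenylcyclopent-2-en-1-one, via 1-ethenyl-3-ethoxycyclopent-2-en-1-ol 2 (not isolated)
Conditions: vinylMgBr, THF, 0 °C; then 1 M HCl, 0 °C to rt
Reagents that add atoms: vinylmagnesium bromide, C=C[Mg]Br
Why: 1,2-addition to the vinylogous ester followed by acid hydrolysis with allylic transposition (Stork–Danheiser sequence) should give the 3-substituted enone.

Step 2
Reactants: 3 3-ethenylcyclopent-2-en-1-one
Product: 4 3-(2-iodoethyl)cyclopent-2-en-1-one
Conditions: HI (57% in H2O), MeCN, 0 °C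
Reagents that add atoms: hydrogen iodide, I
Why: conjugate 1,6-hydroiodination of the linear dienone should place iodide on the terminal carbon and restore the conjugated enone, the reversible 1,4-adduct draining to this product.

Step 3
Reactants: 4 3-(2-iodoethyl)cyclopent-2-en-1-one
Product: 6 (R)-{[3-(2-iodoethyl)-3-methylcyclopent-1-en-1-yl]oxy}trimethylsilane, via dimethylaluminium enolate 5 (not isolated)
Conditions: Me3Al, Cu(OTf)2 (5 mol%), chiral sulfonate-bearing N-heterocyclic carbene ligand (5 mol%), THF, −78 °C; then TMSOTf, −78 to 0 °C; aq. NaHCO3 work-up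
Reagents that add atoms: trimethylaluminium, C[Al](C)C; trimethylsilyl trifluoromethanesulfonate, C[Si](C)(C)OS(=O)(=O)C(F)(F)F
Why: copper-catalysed enantioselective conjugate addition of methyl to a β-substituted cyclopentenone sets the quaternary centre under ligand control (ligand enantiomer chosen for R), and O-silylation of the aluminium enolate fixes the enol double bond on the side of the new quaternary carbon.

Step 4
Reactants: 7 but-2-yn-1-ol
Product: 8 but-2-ynal
Conditions: activated MnO2, CH2Cl2, rt
Reagents that add atoms: none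
Why: MnO2 oxidises propargylic alcohols selectively to ynals without touching the alkyne.

Step 5
Reactants: 8 but-2-ynal
Product: 9 (Z)-3-iodobut-2-enal
Conditions: NaI, AcOH, rt, dark; used at once
Reagents that add atoms: sodium iodide, [Na+].[I-]
Why: conjugate hydroiodination of an ynal proceeds by anti addition and should give the Z isomer (iodine cis to the formyl group) under kinetic control.

Step 6
Reactants: 6 (R)-{[3-(2-iodoethyl)-3-methylcyclopent-1-en-1-yl]oxy}trimethylsilane; 9 (Z)-3-iodobut-2-enal
Product: 14 (3aS,4S,8aS)-4-hydroxy-6,8a-dimethyl-2,3a,4,7,8,8a-hexahydro-1H-azulen-3-one, via dibutylboron enolate 10 (not isolated), via open boron aldolate 11 (not isolated), via alkylzinc iodide 12 (not isolated), via cyclised boron aldolate 13 (not isolated)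
Conditions: Bu2BOTf, iPr2NEt, CH2Cl2, −78 to 0 °C; 9, −78 °C; then THF, Zn dust, LiCl, 25 °C; Pd(PPh3)4 (5 mol%), 40 °C; pH 7 sodium phosphate buffer/MeOH work-up
Reagents that add atoms: none
Why: Silicon–boron exchange turns 6 into the ring (E)-boron enolate 10, which adds to the aldehyde of 9 through a closed chair transition state (boron aldol, anti-selective for ring enolates) and forms C3a–C4 with both new stereocentres; the aldehyde should approach the enolate face syn to the C8a methyl group and anti to the larger iodoethyl arm, which is what makes the later ring fusion trans. Zinc then inserts into the primary C–I bond of 11 in preference to the unactivated alkenyl C–I bond, zerovalent palladium adds to the alkenyl iodide, and transmetalation with reductive elimination (intramolecular Negishi coupling) forms C6–C7 with retention of the Z geometry. The seven-membered ring therefore closes by reductive elimination from an eight-membered palladacycle at two non-stereogenic carbons, so the aldol stereochemistry is carried over unchanged. Overall this is a formal (4+3) annulation of a 1,4-dinucleophile (enolate carbon and alkylzinc) with a 1,3-dielectrophile (aldehyde and alkenyl iodide); the closest precedents are boron aldol additions of ketone enolates to enals and ring-closing alkyl–alkenyl Negishi couplings. The step needs the aldol to precede the coupling, which is secured by adding zinc and palladium only after the aldol at −78 °C, and it needs chemoselective zinc insertion, which rests on the much slower insertion into alkenyl iodides; the neutral conditions should leave the epimerisable C3a centre and the β-oxygenated ketone intact.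

Step 7
Reactants: 14 (3aS,4S,8aS)-4-hydroxy-6,8a-dimethyl-2,3a,4,7,8,8a-hexahydro-1H-azulen-3-one
Product: 15 (3R,3aS,4S,8aS)-6,8a-dimethyl-3-(propan-2-yl)-1,2,3,3a,4,7,8,8a-octahydroazulene-3,4-diol
Conditions: iPrMgCl (3 equiv), LaCl3·2LiCl, THF, −78 to −20 °C; aq. NH4Cl
Reagents that add atoms: isopropylmagnesium chloride, CC(C)[Mg]Cl
Why: LaCl3·2LiCl-promoted Grignard 1,2-addition to the enolisable ketone should occur on the face anti to the C3a substituent and the angular methyl group (as in additions to ring-fusion-flanked cyclopentanones), placing the C3 hydroxyl cis to the methyl group.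

Step 8
Reactants: 15 (3R,3aS,4S,8aS)-6,8a-dimethyl-3-(propan-2-yl)-1,2,3,3a,4,7,8,8a-octahydroazulene-3,4-diol; 16 4-acetoxybenzoyl chloride
Product: 17 (3R,3aS,4S,8aS)-3-hydroxy-6,8a-dimethyl-3-(propan-2-yl)-1,2,3,3a,4,7,8,8a-octahydroazulen-4-yl 4-acetoxybenzoate
Conditions: pyridine, DMAP (10 mol%), CH2Cl2, 0 °C to rt
Reagents that add atoms: none
Why: DMAP-catalysed acylation should take the secondary allylic hydroxyl and leave the hindered tertiary hydroxyl free.

Step 9
Reactants: 17 (3R,3aS,4S,8aS)-3-hydroxy-6,8a-dimethyl-3-(propan-2-yl)-1,2,3,3a,4,7,8,8a-octahydroazulen-4-yl 4-acetoxybenzoate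
Product: 18 (3R,3aS,4S,8aS)-3-hydroxy-6,8a-dimethyl-3-(propan-2-yl)-1,2,3,3a,4,7,8,8a-octahydroazulen-4-yl 4-hydroxybenzoate
Conditions: NH3 (7 M in MeOH), 0 °C
Reagents that add atoms: none
Why: aminolysis should cleave the activated aryl acetate much faster than the hindered alkyl benzoate.

**Compound list**

1 | 3-ethoxycyclopent-2-en-1-one | CCOC1=CC(=O)CC1 | starting material
2 | 1-ethenyl-3-ethoxycyclopent-2-en-1-ol (racemic, formed as its bromomagnesium alkoxide) | CCOC1=CC(O)(C=C)CC1 | intermediate
3 | 3-ethenylcyclopent-2-en-1-one | C=CC1=CC(=O)CC1 | intermediate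
4 | 3-(2-iodoethyl)cyclopent-2-en-1-one | O=C1C=C(CCI)CC1 | intermediate
5 | dimethylaluminium (R)-3-(2-iodoethyl)-3-methylcyclopent-1-en-1-olate | C[Al](C)OC1=C[C@@](C)(CCI)CC1 | intermediate
6 | (R)-{[3-(2-iodoethyl)-3-methylcyclopent-1-en-1-yl]oxy}trimethylsilane | C[Si](C)(C)OC1=C[C@@](C)(CCI)CC1 | intermediate
7 | but-2-yn-1-ol | CC#CCO | starting material
8 | but-2-ynal | CC#CC=O | intermediate
9 | (Z)-3-iodobut-2-enal | C/C(I)=C/C=O | intermediate
10 | dibutyl{[(R)-3-(2-iodoethyl)-3-methylcyclopent-1-en-1-yl]oxy}borane | CCCCB(CCCC)OC1=C[C@@](C)(CCI)CC1 | intermediate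
11 | O-dibutylboryl derivative of (2S,3R)-2-[(1R,2Z)-1-hydroxy-3-iodobut-2-en-1-yl]-3-(2-iodoethyl)-3-methylcyclopentan-1-one (anti aldolate, side chain cis to the ring methyl) | C/C(I)=C/[C@H](OB(CCCC)CCCC)[C@@H]1[C@@](C)(CCI)CCC1=O | intermediate
12 | the same boron aldolate with the 2-iodoethyl arm converted into CH2CH2ZnI | C/C(I)=C/[C@H](OB(CCCC)CCCC)[C@@H]1[C@@](C)(CC[Zn]I)CCC1=O | intermediate
13 | O-dibutylboryl derivative of 14 (trans-fused) | CC1=C[C@H](OB(CCCC)CCCC)[C@@H]2[C@@](C)(CC1)CCC2=O | intermediate
14 | (3aS,4S,8aS)-4-hydroxy-6,8a-dimethyl-2,3a,4,7,8,8a-hexahydro-1H-azulen-3-one (trans-fused, 4-OH trans to the 8a-methyl) | CC1=C[C@H](O)[C@@H]2[C@@](C)(CC1)CCC2=O | intermediate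
15 | (3R,3aS,4S,8aS)-6,8a-dimethyl-3-(propan-2-yl)-1,2,3,3a,4,7,8,8a-octahydroazulene-3,4-diol | CC1=C[C@H](O)[C@@H]2[C@@](C)(CC1)CC[C@@]2(O)C(C)C | intermediate
16 | 4-acetoxybenzoyl chloride | CC(=O)Oc1ccc(cc1)C(Cl)=O | starting material
17 | (3R,3aS,4S,8aS)-3-hydroxy-6,8a-dimethyl-3-(propan-2-yl)-1,2,3,3a,4,7,8,8a-octahydroazulen-4-yl 4-acetoxybenzoate | CC1=C[C@H](OC(=O)c2ccc(OC(C)=O)cc2)[C@@H]2[C@@](C)(CC1)CC[C@@]2(O)C(C)C | intermediate
18 | (3R,3aS,4S,8aS)-3-hydroxy-6,8a-dimethyl-3-(propan-2-yl)-1,2,3,3a,4,7,8,8a-octahydroazulen-4-yl 4-hydroxybenzoate | CC1=C[C@H](OC(=O)c2ccc(O)cc2)[C@@H]2[C@@](C)(CC1)CC[C@@]2(O)C(C)C | target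

**Summary**

Total step count: 9. Longest linear sequence: 7 steps (steps 1, 2, 3, 6, 7, 8, 9); steps 4 and 5 make the three-carbon piece.

**Steps most likely to fail**

Step 6. The aldehyde may not discriminate well between the enolate faces flanked by the methyl group and the iodoethyl arm, which would give the cis-fused series. The alkylzinc may also be protonated or lose β-hydride before the ring closes. The fallback separates the two bond formations and changes the ring-closing reaction. From 6 and 9 the boron aldol is run alone and worked up to the isolated bis-iodide (2S,3R)-2-[(1R,2Z)-1-hydroxy-3-iodobut-2-en-1-yl]-3-(2-iodoethyl)-3-methylcyclopentan-1-one F1, from which any C2 epimer is removed by chromatography. The ring is then closed by nickel-catalysed reductive cross-electrophile coupling of the alkyl iodide with the alkenyl iodide (NiI2, 4,4′-di-tert-butyl-2,2′-bipyridine, Mn powder, NaI, DMA, rt), which needs no organozinc and returns to 14.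

Step 3. The aluminium enolate may resist O-silylation, or the enol silane may hydrolyse on isolation; either would lose the regiodefined enolate on which step 6 depends. In the fallback the conjugate addition to 4 is quenched with acetic anhydride to give the chromatography-stable enol acetate (R)-3-(2-iodoethyl)-3-methylcyclopent-1-en-1-yl acetate F2. This is cleaved with MeLi (2 equiv, THF, −40 °C) to the lithium enolate and transmetalated with Bu2BOTf, which rejoins the route at boron enolate 10.

Step 7. Enolisation or retro-aldol fragmentation of the magnesium aldolate may outrun addition of the hindered secondary Grignard reagent, or addition may occur syn to the angular methyl group. The fallback uses a smaller sp2 nucleophile on a protected substrate. Compound 14 is silylated (Et3SiCl, imidazole) to (3aS,4S,8aS)-6,8a-dimethyl-4-[(triethylsilyl)oxy]-2,3a,4,7,8,8a-hexahydro-1H-azulen-3-one F3. Isopropenylmagnesium bromide with LaCl3·2LiCl then gives (3S,3aS,4S,8aS)-6,8a-dimethyl-3-(prop-1-en-2-yl)-4-[(triethylsilyl)oxy]-1,2,3,3a,4,7,8,8a-octahydroazulen-3-ol F4. Hydrogenation with RhCl(PPh3)3 should saturate only the 1,1-disubstituted alkene to give (3R,3aS,4S,8aS)-6,8a-dimethyl-3-(propan-2-yl)-4-[(triethylsilyl)oxy]-1,2,3,3a,4,7,8,8a-octahydroazulen-3-ol F5, and Bu4NF returns to 15.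

Further compounds
F1 | step 6 | (2S,3R)-2-[(1R,2Z)-1-hydroxy-3-iodobut-2-en-1-yl]-3-(2-iodoethyl)-3-methylcyclopentan-1-one | C/C(I)=C/[C@H](O)[C@@H]1[C@@](C)(CCI)CCC1=O
F2 | step 3 | (R)-3-(2-iodoethyl)-3-methylcyclopent-1-en-1-yl acetate | CC(=O)OC1=C[C@@](C)(CCI)CC1
F3 | step 7 | (3aS,4S,8aS)-6,8a-dimethyl-4-[(triethylsilyl)oxy]-2,3a,4,7,8,8a-hexahydro-1H-azulen-3-one | CC1=C[C@H](O[Si](CC)(CC)CC)[C@@H]2[C@@](C)(CC1)CCC2=O
F4 | step 7 | (3S,3aS,4S,8aS)-6,8a-dimethyl-3-(prop-1-en-2-yl)-4-[(triethylsilyl)oxy]-1,2,3,3a,4,7,8,8a-octahydroazulen-3-ol | CC1=C[C@H](O[Si](CC)(CC)CC)[C@@H]2[C@@](C)(CC1)CC[C@@]2(O)C(C)=C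
F5 | step 7 | (3R,3aS,4S,8aS)-6,8a-dimethyl-3-(propan-2-yl)-4-[(triethylsilyl)oxy]-1,2,3,3a,4,7,8,8a-octahydroazulen-3-ol | CC1=C[C@H](O[Si](CC)(CC)CC)[C@@H]2[C@@](C)(CC1)CC[C@@]2(O)C(C)C
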